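Late in a run with reagent to spare, once the substrate is consumed, the excess of left-handed product is what the contest between consumption and racemisation has left, and these flasks ask how far each reagent charge has carried that contest by 1.0 min.

    reagent + free catalyst + left-handed substrate → free catalyst + left-handed product (k1 = 1.13 × 10⁵ M⁻² s⁻¹)
    reagent + free catalyst + right-handed substrate → free catalyst + right-handed product (k2 = 52800 M⁻² s⁻¹)
    left-handed substrate ⇌ right-handed substrate (k3 = 0.00675 s⁻¹)
    free catalyst ⇌ dormant form (K4 = 1.0, k4 = 0.471 s⁻¹)
    free catalyst + impurity → spent catalyst (k5 = 3.42 × 10⁵ M⁻¹ s⁻¹)

all flasks: left-handed substrate 0.013 M; free catalyst 0.1 mol%; impurity 1.6 µM; right-handed substrate 0.013 M; time 1.0 min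

|  | reagent |
|---|---|
| Wednesday's | 1.00 equiv |
| Thursday's | 2.00 equiv |
| Tuesday's | 4.00 equiv |
| Saturday's | 8.00 equiv |
| Monday's | 15.0 equiv |

- free catalyst is single-handed; left-handed substrate and right-handed substrate are mirror images of each other, charged as a racemate, each of them at the stated concentration
- an excess is the difference of the two amounts in percent of their sum
- "hardly changes" means that all values lie within two and a half points (for a concentration: within two and a half percent of the largest)
- run time (Wednesday's): 1.0 min

- excess of left-handed product over right-handed product at the end for Wednesday's, Thursday's, Tuesday's, Saturday's, Monday's, in this order
- how the row runs (hardly changes / rises, then falls / falls all the way / falls, then rises / rises all the way)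

Which concentration sets the rate? Both consuming steps carry c(free catalyst) and c(reagent), so the first question is how much free catalyst works. Of the 13.0 µM charged, the impurity takes 1.6 µM with a lifetime of about 0.225 s, and the exchange with the dormant form relaxes in 1.06 s; both are much shorter than the run, so c(free catalyst) soon stays at 5.70 µM.

Where reagent is in excess, each substrate is then consumed in a pseudo-first-order way, and the two constants stand in the ratio of the selectivity factor, 2.14. At the start this gives an excess of 36.3%, which holds while the two substrates stand equal.

Does it keep them equal? Call D the left-handed substrate's pseudo-first-order constant divided by the racemisation constant 0.00675 s⁻¹. Following a molecule through its branches until consumption, at constant D, gives a late excess equal to the selectivity factor less one, over the selectivity factor plus one plus D. The substrates take two equivalents of reagent, so Monday's mean reagent is its charge less one equivalent, 0.182 M. This makes D 17.4 and Monday's late excess 5.56%. Monday's slower route has a lifetime of 18.3 s, shorter than the run, so that flask should lie near this late value. Wednesday's reagent covers half of the substrates, so the reckoning by hand expects the row to fall from just under 36.3% towards 5.56%.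

The forecast gives 33%, 30%, 23.5%, 15% and 7.3%, a row that falls all the way, on the ground that “more reagent drives the run toward full conversion of the racemising substrate”. Its Monday's figure is higher than the 5.56% reckoned here, which is an estimate for late times and not a value at 1.0 min.

The simulation gives 33.1%, 29.8%, 23.8%, 14.5% and 6.80%, a row that falls all the way. Monday's flask stands at 6.80%, higher than the rule's 5.56%, with 0.203% left-handed and 1.53% right-handed substrate still present, and at 10.0 min its products, 52.8% and 47.2%, show an excess of 5.67%. For Saturday's flask, D is 8.68 and the rule gives 9.64%, while its products at 10.0 min, 55.0% and 45.0%, show an excess of 10.0%.

The numbers were set for the occasion; the run is a simulation.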